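The route rests on disconnecting the O1–C2 bond of the dihydrobenzofuran. C2 is the benzylic carbon para to the C4 oxygen of syringyl ring C; with that phenol free, Ag2O oxidises the C2 methylene to a para-quinone methide held next to the ring D phenol oxygen O1, which adds and closes the furan trans to the C3 substituent in one operation. The precursor is an (S)-2,3-diarylpropanol silyl ether carrying both phenols free, ring D deactivated by its para ester, with C3 set by auxiliary alkylation. The two erythro arylglycerol units are then joined convergently by auxiliary-controlled aldol chemistry, and the enal is made last.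

Key step: step 13

Remarks
- Ring A is the guaiacyl ring, rings B and C are the syringyl rings, ring D is the benzene ring of the dihydrobenzofuran (O1, C2, C3, C3a, C5, C7, C7a). In each arylglycerol unit Cα is the benzylic carbinol, Cβ the aryloxy-bearing carbon, Cγ the CH2OH carbon; unit 1 sits on ring A, unit 2 on ring B.
- The target is trans-(2R,3S) in the dihydrobenzofuran and erythro (αR,βS) in both units. C3 of 18 is (S); the same spatial arrangement is (3S) in 20 and in the target, and the (S)-auxiliary of step 9 delivers it. No structural correction was needed and the disconnection is unchanged.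
- Assumption: the boron aldol of an aryloxyacetyl imide gives the syn (threo) relationship, so each unit is built with the (R)-auxiliary, which fixes Cβ, and Cα is then inverted.
- Ag2O is preferred to a quinone oxidant in step 13 because 20 keeps an oxidisable syringyl phenol.

Step 1
Reactants: 1 syringaldehyde
Product: 2 4-(benzyloxy)-3,5-dimethoxybenzaldehyde
Conditions: BnBr, K2CO3, DMF, 60 °C
Reagents that add atoms: benzyl bromide, BrCc1ccccc1
Why: Williamson etherification of the phenoxide should proceed cleanly because the aldehyde is inert to carbonate.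

Step 2
Reactants: 2 4-(benzyloxy)-3,5-dimethoxybenzaldehyde
Product: 3 [4-(benzyloxy)-3,5-dimethoxyphenyl]methanol
Conditions: NaBH4, MeOH, 0 °C
Reagents that add atoms: none
Why: Borohydride reduction of an aromatic aldehyde gives the benzylic alcohol and leaves the benzyl ether untouched.

Step 3
Reactants: 3 [4-(benzyloxy)-3,5-dimethoxyphenyl]methanol
Product: 4 2-(benzyloxy)-5-(bromomethyl)-1,3-dimethoxybenzene
Conditions: PBr3, CH2Cl2, 0 °C
Reagents that add atoms: phosphorus tribromide, BrP(Br)Br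
Why: Bromination of a benzylic alcohol with PBr3 (SN2 on the phosphite ester) should give a bromide stable enough to use at once, since the 4-alkoxy group is twisted out of conjugation by its two methoxy neighbours.

Step 4
Reactants: 5 methyl vanillate
Product: 6 methyl 4-(allyloxy)-3-methoxybenzoate
Conditions: allyl bromide, K2CO3, acetone, reflux
Reagents that add atoms: allyl bromide, C=CCBr
Why: Williamson O-allylation of an acidic phenol para to an ester is routine.

Step 5
Reactants: 6 methyl 4-(allyloxy)-3-methoxybenzoate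
Product: 7 methyl 3-allyl-4-hydroxy-5-methoxybenzoate
Conditions: PhNEt2, 200 °C
Reagents that add atoms: none
Why: The aromatic Claisen rearrangement can deliver the allyl group only to the one free ortho carbon, the other being blocked by the methoxy group.

Step 6
Reactants: 7 methyl 3-allyl-4-hydroxy-5-methoxybenzoate
Product: 8 methyl 3-allyl-4-(benzyloxy)-5-methoxybenzoate
Conditions: BnBr, K2CO3, DMF, 60 °C
Reagents that add atoms: benzyl bromide, BrCc1ccccc1
Why: Williamson benzylation masks the ring D phenol for the ozonolysis and enolate steps with the same group as ring C, so that one hydrogenolysis frees both.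

Step 7
Reactants: 8 methyl 3-allyl-4-(benzyloxy)-5-methoxybenzoate
Product: 10 2-[2-(benzyloxy)-3-methoxy-5-(methoxycarbonyl)phenyl]acetic acid, via arylacetaldehyde 9 (not isolated)
Conditions: O3, CH2Cl2/MeOH, −78 °C; Me2S, −78 °C → rt; then NaClO2, NaH2PO4, 2-methyl-2-butene, t-BuOH/H2O, rt
Reagents that add atoms: ozone, [O-][O+]=O; sodium chlorite, [Na+].[O-]Cl=O
Why: Ozonolysis with reductive work-up cleaves the terminal alkene much faster than the ester-deactivated arene, and Pinnick oxidation of the crude aldehyde gives the acid without touching the benzyl ether or the ester.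

Step 8
Reactants: 10 2-[2-(benzyloxy)-3-methoxy-5-(methoxycarbonyl)phenyl]acetic acid; 11 (S)-4-benzyl-2-oxazolidinone
Product: 13 (4S)-4-benzyl-3-{[2-(benzyloxy)-3-methoxy-5-(methoxycarbonyl)phenyl]acetyl}oxazolidin-2-one, via mixed pivalic anhydride 12 (not isolated)
Conditions: t-BuCOCl, Et3N, THF, −20 °C; then LiCl, 11, −20 °C → rt
Reagents that add atoms: none
Why: Mixed-anhydride N-acylation of the oxazolidinone under LiCl/Et3N activation occurs at the less hindered arylacetyl carbonyl and needs no strong base, so the methyl ester is safe.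

Step 9
Reactants: 13 (4S)-4-benzyl-3-{[2-(benzyloxy)-3-methoxy-5-(methoxycarbonyl)phenyl]acetyl}oxazolidin-2-one; 4 2-(benzyloxy)-5-(bromomethyl)-1,3-dimethoxybenzene
Product: 15 (4S)-4-benzyl-3-{(2S)-3-[4-(benzyloxy)-3,5-dimethoxyphenyl]-2-[2-(benzyloxy)-3-methoxy-5-(methoxycarbonyl)phenyl]propanoyl}oxazolidin-2-one, via sodium Z-enolate 14 (not isolated)
Conditions: NaN(SiMe3)2, THF, −78 °C; then 4, −78 → −30 °C; AcOH quench
Reagents that add atoms: none
Why: Evans asymmetric alkylation: the chelated Z-enolate is shielded on one face by the 4-benzyl group, so the reactive benzylic bromide enters from the other face and sets C3 as (S), with slightly substoichiometric base and a cold acidic quench protecting the acidic α-aryl centre from epimerisation.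

Step 10
Reactants: 15 (4S)-4-benzyl-3-{(2S)-3-[4-(benzyloxy)-3,5-dimethoxyphenyl]-2-[2-(benzyloxy)-3-methoxy-5-(methoxycarbonyl)phenyl]propanoyl}oxazolidin-2-one
Product: 16 methyl 4-(benzyloxy)-3-{(2S)-1-[4-(benzyloxy)-3,5-dimethoxyphenyl]-3-hydroxypropan-2-yl}-5-methoxybenzoate
Conditions: NaBH4, THF/H2O (4:1), 0 °C → rt
Reagents that add atoms: none
Why: Reductive cleavage of the N-acyl oxazolidinone with NaBH4 in wet THF gives the primary alcohol and returns the auxiliary, while the methyl benzoate is not reduced and the transient aldehyde is reduced faster than it can enolise.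

Step 11
Reactants: 16 methyl 4-(benzyloxy)-3-{(2S)-1-[4-(benzyloxy)-3,5-dimethoxyphenyl]-3-hydroxypropan-2-yl}-5-methoxybenzoate
Product: 17 methyl 4-(benzyloxy)-3-{(2S)-1-[4-(benzyloxy)-3,5-dimethoxyphenyl]-3-[(tert-butyldimethylsilyl)oxy]propan-2-yl}-5-methoxybenzoate
Conditions: TBSCl, imidazole, DMF, rt
Reagents that add atoms: tert-butyldimethylsilyl chloride, CC(C)(C)[Si](C)(C)Cl
Why: Silylation of the only hydroxyl group is straightforward.

Step 12
Reactants: 17 methyl 4-(benzyloxy)-3-{(2S)-1-[4-(benzyloxy)-3,5-dimethoxyphenyl]-3-[(tert-butyldimethylsilyl)oxy]propan-2-yl}-5-methoxybenzoate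
Product: 18 methyl 3-{(2S)-1-[(tert-butyldimethylsilyl)oxy]-3-(4-hydroxy-3,5-dimethoxyphenyl)propan-2-yl}-4-hydroxy-5-methoxybenzoate
Conditions: H2 (1 atm), 10% Pd/C, EtOAc, rt
Reagents that add atoms: none
Why: Hydrogenolysis removes both benzyl ethers in one operation, and the aprotic solvent keeps the silyl ether and the ester intact.

Step 13
Reactants: 18 methyl 3-{(2S)-1-[(tert-butyldimethylsilyl)oxy]-3-(4-hydroxy-3,5-dimethoxyphenyl)propan-2-yl}-4-hydroxy-5-methoxybenzoate
Product: 20 methyl (2R,3S)-3-{[(tert-butyldimethylsilyl)oxy]methyl}-2-(4-hydroxy-3,5-dimethoxyphenyl)-7-methoxy-2,3-dihydro-1-benzofuran-5-carboxylate, via para-quinone methide 19 (not isolated)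
Conditions: Ag2O, CH2Cl2, rt, dark
Reagents that add atoms: none
Why: Ag2O takes the ring C phenol through its phenoxyl radical, which cannot couple because both ortho positions carry methoxy groups, to the para-quinone methide 19 by removing the benzylic hydrogen at C2, so that C2 becomes an electrophilic exocyclic alkene carbon; O1 of the ring D phenol then attacks it in a vinylogous (1,6) conjugate addition that restores the aromaticity of ring C. The closest known reaction type is the oxidation of 4-alkyl-2,6-dialkoxyphenols to para-quinone methides with intramolecular capture by a phenol, as in oxidative cyclisations of diarylpropanes to flavans. The furan ring closes in a 5-exo-trig mode. The new centre C2 is controlled by the C3 silyloxymethyl group set in step 9, the aryl group taking the face opposite to it, and because the addition can revert through 19 the trans (2R,3S) isomer is also the thermodynamic product. The step needs oxidation of ring C and not ring D, which the para ester on ring D and the two donor methoxy groups on ring C secure, and it needs the product phenol to survive, which a mild heterogeneous oxidant used near stoichiometry without base or nucleophilic solvent favours.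

Step 14
Reactants: 21 (R)-4-benzyl-2-oxazolidinone; 22 bromoacetyl bromide
Product: 24 (4R)-4-benzyl-3-(bromoacetyl)oxazolidin-2-one, via N-lithio oxazolidinone 23 (not isolated)
Conditions: n-BuLi, THF, −78 °C; then 22, −78 °C
Reagents that add atoms: none
Why: N-acylation of the lithiated oxazolidinone is selective because the acyl bromide reacts far faster than the alkyl bromide at −78 °C.

Step 15
Reactants: 25 vanillin
Product: 26 3-methoxy-4-[(triisopropylsilyl)oxy]benzaldehyde
Conditions: TIPSCl, imidazole, DMF, rt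
Reagents that add atoms: triisopropylsilyl chloride, CC(C)[Si](Cl)(C(C)C)C(C)C
Why: Phenol silylation; the bulky aryl silyl ether should resist the hydride and mildly basic steps that follow and leaves with fluoride at the end.

Step 16
Reactants: 27 methyl syringate; 24 (4R)-4-benzyl-3-(bromoacetyl)oxazolidin-2-one
Product: 28 methyl 4-{2-[(4R)-4-benzyl-2-oxooxazolidin-3-yl]-2-oxoethoxy}-3,5-dimethoxybenzoate
Conditions: K2CO3, acetone, rt
Reagents that add atoms: none
Why: Williamson etherification with a highly activated α-bromo imide; attack of the phenoxide at the imide carbonyl is reversible and unproductive, so SN2 at CH2Br should prevail.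

Step 17
Reactants: 28 methyl 4-{2-[(4R)-4-benzyl-2-oxooxazolidin-3-yl]-2-oxoethoxy}-3,5-dimethoxybenzoate; 26 3-methoxy-4-[(triisopropylsilyl)oxy]benzaldehyde
Product: 30 (4R)-4-benzyl-3-[(2R,3S)-3-hydroxy-2-[2,6-dimethoxy-4-(methoxycarbonyl)phenoxy]-3-{3-methoxy-4-[(triisopropylsilyl)oxy]phenyl}propanoyl]oxazolidin-2-one, via dibutylboron Z-enolate 29 (not isolated)
Conditions: Bu2BOTf, i-Pr2NEt, CH2Cl2, −78 → 0 °C; then 26, −78 → 0 °C; pH 7 buffer, MeOH, 30% H2O2, 0 °C
Reagents that add atoms: none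
Why: Evans syn aldol: the Z-boron enolate reacts through a closed chair transition state with the auxiliary dipole opposed, which sets Cβ of unit 1 in its final configuration and Cα as the epimer (syn, threo).

Step 18
Reactants: 30 (4R)-4-benzyl-3-[(2R,3S)-3-hydroxy-2-[2,6-dimethoxy-4-(methoxycarbonyl)phenoxy]-3-{3-methoxy-4-[(triisopropylsilyl)oxy]phenyl}propanoyl]oxazolidin-2-one
Product: 31 (4R)-4-benzyl-3-[(2R,3R)-2-[2,6-dimethoxy-4-(methoxycarbonyl)phenoxy]-3-{3-methoxy-4-[(triisopropylsilyl)oxy]phenyl}-3-[(4-nitrobenzoyl)oxy]propanoyl]oxazolidin-2-one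
Conditions: PPh3, DIAD, 4-O2NC6H4CO2H, THF, −20 °C → rt
Reagents that add atoms: 4-nitrobenzoic acid, OC(=O)c1ccc(cc1)[N+](=O)[O-]
Why: Mitsunobu inversion: SN2 displacement of the activated benzylic oxygen by the carboxylate inverts Cα to the erythro series, and the low kinetic acidity of the imide α-hydrogen (allylic 1,3-strain) disfavours β-elimination.

Step 19
Reactants: 31 (4R)-4-benzyl-3-[(2R,3R)-2-[2,6-dimethoxy-4-(methoxycarbonyl)phenoxy]-3-{3-methoxy-4-[(triisopropylsilyl)oxy]phenyl}-3-[(4-nitrobenzoyl)oxy]propanoyl]oxazolidin-2-one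
Product: 32 (1R,2S)-2-[4-(hydroxymethyl)-2,6-dimethoxyphenoxy]-1-{3-methoxy-4-[(triisopropylsilyl)oxy]phenyl}propane-1,3-diol
Conditions: LiBH4, MeOH (4 equiv), THF, 0 → 40 °C
Reagents that add atoms: none
Why: Hydride reduction with LiBH4 should cleave the imide to the Cγ alcohol, the nitrobenzoate to the free Cα alcohol and the methyl benzoate to the benzylic alcohol in one pot, while the nitro group and the silyl ether are inert.

Step 20
Reactants: 32 (1R,2S)-2-[4-(hydroxymethyl)-2,6-dimethoxyphenoxy]-1-{3-methoxy-4-[(triisopropylsilyl)oxy]phenyl}propane-1,3-diol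
Product: 33 {4-[((4R,5S)-2,2-dimethyl-4-{3-methoxy-4-[(triisopropylsilyl)oxy]phenyl}-1,3-dioxan-5-yl)oxy]-3,5-dimethoxyphenyl}methanol
Conditions: Me2C(OMe)2, PPTS (cat.), CH2Cl2, rt
Reagents that add atoms: 2,2-dimethoxypropane, COC(C)(C)OC
Why: Transacetalisation gives the six-membered acetonide of the 1,3-diol only, since the isolated benzylic alcohol cannot form a cyclic acetal and is freed again on aqueous work-up.

Step 21
Reactants: 33 {4-[((4R,5S)-2,2-dimethyl-4-{3-methoxy-4-[(triisopropylsilyl)oxy]phenyl}-1,3-dioxan-5-yl)oxy]-3,5-dimethoxyphenyl}methanol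
Product: 34 4-[((4R,5S)-2,2-dimethyl-4-{3-methoxy-4-[(triisopropylsilyl)oxy]phenyl}-1,3-dioxan-5-yl)oxy]-3,5-dimethoxybenzaldehyde
Conditions: activated MnO2, CH2Cl2, rt
Reagents that add atoms: none
Why: MnO2 oxidation of the only free, benzylic alcohol stops at the aldehyde.

Step 22
Reactants: 20 methyl (2R,3S)-3-{[(tert-butyldimethylsilyl)oxy]methyl}-2-(4-hydroxy-3,5-dimethoxyphenyl)-7-methoxy-2,3-dihydro-1-benzofuran-5-carboxylate; 24 (4R)-4-benzyl-3-(bromoacetyl)oxazolidin-2-one
Product: 35 methyl (2R,3S)-2-(4-{2-[(4R)-4-benzyl-2-oxooxazolidin-3-yl]-2-oxoethoxy}-3,5-dimethoxyphenyl)-3-{[(tert-butyldimethylsilyl)oxy]methyl}-7-methoxy-2,3-dihydro-1-benzofuran-5-carboxylate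
Conditions: K2CO3, acetone, rt
Reagents that add atoms: none
Why: Williamson etherification of the only acidic hydroxyl; mild carbonate at room temperature should leave the benzylic aryl ether, the ester and the silyl ether intact, and alkylation removes the phenol that makes 20 oxidisable.

Step 23
Reactants: 35 methyl (2R,3S)-2-(4-{2-[(4R)-4-benzyl-2-oxooxazolidin-3-yl]-2-oxoethoxy}-3,5-dimethoxyphenyl)-3-{[(tert-butyldimethylsilyl)oxy]methyl}-7-methoxy-2,3-dihydro-1-benzofuran-5-carboxylate; 34 4-[((4R,5S)-2,2-dimethyl-4-{3-methoxy-4-[(triisopropylsilyl)oxy]phenyl}-1,3-dioxan-5-yl)oxy]-3,5-dimethoxybenzaldehyde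
Product: 37 syn aldol adduct: (4R)-4-benzyloxazolidin-2-one N-acylated by a (2R,3S)-3-hydroxypropanoyl chain that bears at C2 the ring C oxygen of 35 and at C3 the ring B aryl group of 34, via dibutylboron Z-enolate 36 (not isolated)
Conditions: Bu2BOTf, i-Pr2NEt, CH2Cl2, −78 → 0 °C; then 34, −78 → 0 °C; pH 7 buffer, MeOH, 30% H2O2, 0 °C
Reagents that add atoms: none
Why: Evans syn aldol under reagent control, the stereocentres of both partners being too remote to interfere, sets Cβ of unit 2 correctly and Cα as the epimer while joining the two fragments.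

Step 24
Reactants: 37 syn aldol adduct of 35 and 34
Product: 38 (2R,3R) 4-nitrobenzoate of 37, with Cα of unit 2 inverted
Conditions: PPh3, DIAD, 4-O2NC6H4CO2H, THF, −20 °C → rt
Reagents that add atoms: 4-nitrobenzoic acid, OC(=O)c1ccc(cc1)[N+](=O)[O-]
Why: Mitsunobu inversion at the only free hydroxyl converts unit 2 to the erythro series; the ring B carbinol is a poor cation precursor because its para oxygen is twisted out of conjugation, which favours clean SN2.

Step 25
Reactants: 38 (2R,3R) 4-nitrobenzoate of 37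
Product: 39 triol with unit 2 as the (αR,βS) 1,3-diol and the ring D ester reduced to CH2OH
Conditions: LiBH4, MeOH (4 equiv), THF, 0 → 40 °C
Reagents that add atoms: none
Why: The same LiBH4 reduction as in step 19 should remove the auxiliary and the nitrobenzoate and reduce the ring D ester, leaving the acetonide and both silyl ethers.

Step 26
Reactants: 39 triol with unit 2 as the (αR,βS) 1,3-diol
Product: 40 bis-acetonide with free ring D benzylic alcohol
Conditions: Me2C(OMe)2, PPTS (cat.), CH2Cl2, rt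
Reagents that add atoms: 2,2-dimethoxypropane, COC(C)(C)OC
Why: Acetonide formation masks the Cα and Cγ hydroxyls of unit 2 and so singles out the ring D benzylic alcohol for oxidation.

Step 27
Reactants: 40 bis-acetonide with free ring D benzylic alcohol
Product: 41 bis-acetonide ring D aldehyde (formyl group at C5)
Conditions: activated MnO2, CH2Cl2, rt
Reagents that add atoms: none
Why: MnO2 oxidation of the only free hydroxyl, a benzylic alcohol para to O1, gives the aldehyde.

Step 28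
Reactants: 41 bis-acetonide ring D aldehyde; 42 (triphenylphosphoranylidene)acetaldehyde
Product: 43 fully protected (E)-enal
Conditions: 42 (1.3 equiv), toluene, 80 °C
Reagents that add atoms: none
Why: Wittig olefination with the stabilised formyl ylide gives the (E)-cinnamaldehyde, and limiting the ylide restrains a second homologation.

Step 29
Reactants: 43 fully protected (E)-enal
Product: 45 target CNP0192639.1, via desilylated bis-acetonide 44 (not isolated)
Conditions: Bu4NF, AcOH, THF, 0 °C → rt; then 1 M aq HCl, rt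
Reagents that add atoms: none
Why: Buffered fluoride desilylation frees the ring A phenol and the C3 hydroxymethyl group, and mild aqueous acid then hydrolyses the two acetonides at their acetal carbons without ionising the benzylic C–O bonds or touching the enal.

Compound list
1 | syringaldehyde | COc1cc(C=O)cc(OC)c1O | starting material
2 | 4-(benzyloxy)-3,5-dimethoxybenzaldehyde | COc1cc(C=O)cc(OC)c1OCc2ccccc2 | intermediate
3 | [4-(benzyloxy)-3,5-dimethoxyphenyl]methanol | COc1cc(CO)cc(OC)c1OCc2ccccc2 | intermediate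
4 | 2-(benzyloxy)-5-(bromomethyl)-1,3-dimethoxybenzene | COc1cc(CBr)cc(OC)c1OCc2ccccc2 | intermediate
5 | methyl vanillate | COC(=O)c1ccc(O)c(OC)c1 | starting material
6 | methyl 4-(allyloxy)-3-methoxybenzoate | COC(=O)c1ccc(OCC=C)c(OC)c1 | intermediate
7 | methyl 3-allyl-4-hydroxy-5-methoxybenzoate | COC(=O)c1cc(OC)c(O)c(CC=C)c1 | intermediate
8 | methyl 3-allyl-4-(benzyloxy)-5-methoxybenzoate | COC(=O)c1cc(OC)c(OCc2ccccc2)c(CC=C)c1 | intermediate
9 | methyl 4-(benzyloxy)-3-methoxy-5-(2-oxoethyl)benzoate | COC(=O)c1cc(OC)c(OCc2ccccc2)c(CC=O)c1 | intermediate (not isolated)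
10 | 2-[2-(benzyloxy)-3-methoxy-5-(methoxycarbonyl)phenyl]acetic acid | COC(=O)c1cc(OC)c(OCc2ccccc2)c(CC(=O)O)c1 | intermediate
11 | (S)-4-benzyl-2-oxazolidinone | O=C1OC[C@H](Cc2ccccc2)N1 | starting material
12 | mixed anhydride of acid 10 and pivalic acid | COC(=O)c1cc(OC)c(OCc2ccccc2)c(CC(=O)OC(=O)C(C)(C)C)c1 | intermediate (not isolated)
13 | (4S)-4-benzyl-3-{[2-(benzyloxy)-3-methoxy-5-(methoxycarbonyl)phenyl]acetyl}oxazolidin-2-one | COC(=O)c1cc(OC)c(OCc2ccccc2)c(CC(=O)N3[C@@H](Cc4ccccc4)COC3=O)c1 | intermediate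
14 | sodium Z-enolate of imide 13 | COC(=O)c1cc(OC)c(OCc2ccccc2)c(/C=C(\[O-])N3[C@@H](Cc4ccccc4)COC3=O)c1.[Na+] | intermediate (not isolated)
15 | (4S)-4-benzyl-3-{(2S)-3-[4-(benzyloxy)-3,5-dimethoxyphenyl]-2-[2-(benzyloxy)-3-methoxy-5-(methoxycarbonyl)phenyl]propanoyl}oxazolidin-2-one | COC(=O)c1cc(OC)c(OCc2ccccc2)c(c1)[C@@H](C(=O)N3[C@@H](Cc4ccccc4)COC3=O)Cc5cc(OC)c(OCc6ccccc6)c(OC)c5 | intermediate
16 | methyl 4-(benzyloxy)-3-{(2S)-1-[4-(benzyloxy)-3,5-dimethoxyphenyl]-3-hydroxypropan-2-yl}-5-methoxybenzoate | COC(=O)c1cc(OC)c(OCc2ccccc2)c(c1)[C@@H](CO)Cc3cc(OC)c(OCc4ccccc4)c(OC)c3 | intermediate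
17 | methyl 4-(benzyloxy)-3-{(2S)-1-[4-(benzyloxy)-3,5-dimethoxyphenyl]-3-[(tert-butyldimethylsilyl)oxy]propan-2-yl}-5-methoxybenzoate | COC(=O)c1cc(OC)c(OCc2ccccc2)c(c1)[C@@H](CO[Si](C)(C)C(C)(C)C)Cc3cc(OC)c(OCc4ccccc4)c(OC)c3 | intermediate
18 | methyl 3-{(2S)-1-[(tert-butyldimethylsilyl)oxy]-3-(4-hydroxy-3,5-dimethoxyphenyl)propan-2-yl}-4-hydroxy-5-methoxybenzoate | COC(=O)c1cc(OC)c(O)c(c1)[C@@H](CO[Si](C)(C)C(C)(C)C)Cc2cc(OC)c(O)c(OC)c2 | intermediate
19 | para-quinone methide of 18: methyl 3-{(2S)-1-[(tert-butyldimethylsilyl)oxy]-3-(3,5-dimethoxy-4-oxocyclohexa-2,5-dien-1-ylidene)propan-2-yl}-4-hydroxy-5-methoxybenzoate | COC(=O)c1cc(OC)c(O)c(c1)[C@@H](CO[Si](C)(C)C(C)(C)C)C=C2C=C(OC)C(=O)C(OC)=C2 | intermediate (not isolated)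
20 | methyl (2R,3S)-3-{[(tert-butyldimethylsilyl)oxy]methyl}-2-(4-hydroxy-3,5-dimethoxyphenyl)-7-methoxy-2,3-dihydro-1-benzofuran-5-carboxylate (trans) | COc1cc([C@@H]2Oc3c(OC)cc(C(=O)OC)cc3[C@H]2CO[Si](C)(C)C(C)(C)C)cc(OC)c1O | intermediate
21 | (R)-4-benzyl-2-oxazolidinone | O=C1OC[C@@H](Cc2ccccc2)N1 | starting material
22 | bromoacetyl bromide | BrCC(Br)=O | starting material
23 | N-lithio salt of 21 | [Li+].O=C1OC[C@@H](Cc2ccccc2)[N-]1 | intermediate (not isolated)
24 | (4R)-4-benzyl-3-(bromoacetyl)oxazolidin-2-one | BrCC(=O)N1[C@H](Cc2ccccc2)COC1=O | intermediate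
25 | vanillin | COc1cc(C=O)ccc1O | starting material
26 | 3-methoxy-4-[(triisopropylsilyl)oxy]benzaldehyde | COc1cc(C=O)ccc1O[Si](C(C)C)(C(C)C)C(C)C | intermediate
27 | methyl syringate (methyl 4-hydroxy-3,5-dimethoxybenzoate) | COC(=O)c1cc(OC)c(O)c(OC)c1 | starting material
28 | methyl 4-{2-[(4R)-4-benzyl-2-oxooxazolidin-3-yl]-2-oxoethoxy}-3,5-dimethoxybenzoate | COC(=O)c1cc(OC)c(OCC(=O)N2[C@H](Cc3ccccc3)COC2=O)c(OC)c1 | intermediate
29 | dibutylboron Z-enolate of 28 | COC(=O)c1cc(OC)c(O/C=C(\OB(CCCC)CCCC)N2[C@H](Cc3ccccc3)COC2=O)c(OC)c1 | intermediate (not isolated)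
30 | (4R)-4-benzyl-3-[(2R,3S)-3-hydroxy-2-[2,6-dimethoxy-4-(methoxycarbonyl)phenoxy]-3-{3-methoxy-4-[(triisopropylsilyl)oxy]phenyl}propanoyl]oxazolidin-2-one (syn) | COc1cc(ccc1O[Si](C(C)C)(C(C)C)C(C)C)[C@H](O)[C@H](C(=O)N2[C@H](Cc3ccccc3)COC2=O)Oc4c(OC)cc(cc4OC)C(=O)OC | intermediate
31 | (4R)-4-benzyl-3-[(2R,3R)-2-[2,6-dimethoxy-4-(methoxycarbonyl)phenoxy]-3-{3-methoxy-4-[(triisopropylsilyl)oxy]phenyl}-3-[(4-nitrobenzoyl)oxy]propanoyl]oxazolidin-2-one | COc1cc(ccc1O[Si](C(C)C)(C(C)C)C(C)C)[C@@H](OC(=O)c5ccc(cc5)[N+](=O)[O-])[C@H](C(=O)N2[C@H](Cc3ccccc3)COC2=O)Oc4c(OC)cc(cc4OC)C(=O)OC | intermediate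
32 | (1R,2S)-2-[4-(hydroxymethyl)-2,6-dimethoxyphenoxy]-1-{3-methoxy-4-[(triisopropylsilyl)oxy]phenyl}propane-1,3-diol (erythro) | COc1cc(ccc1O[Si](C(C)C)(C(C)C)C(C)C)[C@@H](O)[C@H](CO)Oc2c(OC)cc(CO)cc2OC | intermediate
33 | {4-[((4R,5S)-2,2-dimethyl-4-{3-methoxy-4-[(triisopropylsilyl)oxy]phenyl}-1,3-dioxan-5-yl)oxy]-3,5-dimethoxyphenyl}methanol | COc1cc(ccc1O[Si](C(C)C)(C(C)C)C(C)C)[C@@H](OC(C)(C)OC2)[C@H]2Oc3c(OC)cc(CO)cc3OC | intermediate
34 | 4-[((4R,5S)-2,2-dimethyl-4-{3-methoxy-4-[(triisopropylsilyl)oxy]phenyl}-1,3-dioxan-5-yl)oxy]-3,5-dimethoxybenzaldehyde | COc1cc(ccc1O[Si](C(C)C)(C(C)C)C(C)C)[C@@H](OC(C)(C)OC2)[C@H]2Oc3c(OC)cc(C=O)cc3OC | intermediate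
35 | methyl (2R,3S)-2-(4-{2-[(4R)-4-benzyl-2-oxooxazolidin-3-yl]-2-oxoethoxy}-3,5-dimethoxyphenyl)-3-{[(tert-butyldimethylsilyl)oxy]methyl}-7-methoxy-2,3-dihydro-1-benzofuran-5-carboxylate | COc1cc([C@@H]2Oc3c(OC)cc(C(=O)OC)cc3[C@H]2CO[Si](C)(C)C(C)(C)C)cc(OC)c1OCC(=O)N4[C@H](Cc5ccccc5)COC4=O | intermediate
36 | dibutylboron Z-enolate of 35 | COc1cc([C@@H]2Oc3c(OC)cc(C(=O)OC)cc3[C@H]2CO[Si](C)(C)C(C)(C)C)cc(OC)c1O/C=C(\OB(CCCC)CCCC)N4[C@H](Cc5ccccc5)COC4=O | intermediate (not isolated)
37 | syn aldol adduct of 35 and 34: (2R,3S)-3-hydroxy acyl chain on the (4R)-auxiliary, unit 1 as (4R,5S) acetonide, dihydrobenzofuran (2R,3S) | COc1cc(ccc1O[Si](C(C)C)(C(C)C)C(C)C)[C@@H](OC(C)(C)OC2)[C@H]2Oc3c(OC)cc(cc3OC)[C@H](O)[C@H](C(=O)N4[C@H](Cc5ccccc5)COC4=O)Oc6c(OC)cc(cc6OC)[C@@H]7Oc8c(OC)cc(C(=O)OC)cc8[C@H]7CO[Si](C)(C)C(C)(C)C | intermediate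
38 | (2R,3R) 4-nitrobenzoate of 37, Cα of unit 2 inverted | COc1cc(ccc1O[Si](C(C)C)(C(C)C)C(C)C)[C@@H](OC(C)(C)OC2)[C@H]2Oc3c(OC)cc(cc3OC)[C@@H](OC(=O)c9ccc(cc9)[N+](=O)[O-])[C@H](C(=O)N4[C@H](Cc5ccccc5)COC4=O)Oc6c(OC)cc(cc6OC)[C@@H]7Oc8c(OC)cc(C(=O)OC)cc8[C@H]7CO[Si](C)(C)C(C)(C)C | intermediate
39 | triol: unit 2 as (αR,βS) 1,3-diol, ring D C5 as CH2OH, unit 1 acetonide, TIPS and TBS ethers kept | COc1cc(ccc1O[Si](C(C)C)(C(C)C)C(C)C)[C@@H](OC(C)(C)OC2)[C@H]2Oc3c(OC)cc(cc3OC)[C@@H](O)[C@H](CO)Oc6c(OC)cc(cc6OC)[C@@H]7Oc8c(OC)cc(CO)cc8[C@H]7CO[Si](C)(C)C(C)(C)C | intermediate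
40 | bis-acetonide (both units as (4R,5S)-2,2-dimethyl-1,3-dioxanes) with ring D C5 as CH2OH | COc1cc(ccc1O[Si](C(C)C)(C(C)C)C(C)C)[C@@H](OC(C)(C)OC2)[C@H]2Oc3c(OC)cc(cc3OC)[C@@H](OC(C)(C)OC4)[C@H]4Oc6c(OC)cc(cc6OC)[C@@H]7Oc8c(OC)cc(CO)cc8[C@H]7CO[Si](C)(C)C(C)(C)C | intermediate
41 | bis-acetonide with ring D C5 as CHO | COc1cc(ccc1O[Si](C(C)C)(C(C)C)C(C)C)[C@@H](OC(C)(C)OC2)[C@H]2Oc3c(OC)cc(cc3OC)[C@@H](OC(C)(C)OC4)[C@H]4Oc6c(OC)cc(cc6OC)[C@@H]7Oc8c(OC)cc(C=O)cc8[C@H]7CO[Si](C)(C)C(C)(C)C | intermediate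
42 | (triphenylphosphoranylidene)acetaldehyde | O=CC=P(c1ccccc1)(c2ccccc2)c3ccccc3 | starting material
43 | fully protected (E)-enal: bis-acetonide, ring A O-TIPS, C3 CH2O-TBS | COc1cc(ccc1O[Si](C(C)C)(C(C)C)C(C)C)[C@@H](OC(C)(C)OC2)[C@H]2Oc3c(OC)cc(cc3OC)[C@@H](OC(C)(C)OC4)[C@H]4Oc6c(OC)cc(cc6OC)[C@@H]7Oc8c(OC)cc(/C=C/C=O)cc8[C@H]7CO[Si](C)(C)C(C)(C)C | intermediate
44 | bis-acetonide of the target with free ring A phenol and free C3 hydroxymethyl group | COc1cc(ccc1O)[C@@H](OC(C)(C)OC2)[C@H]2Oc3c(OC)cc(cc3OC)[C@@H](OC(C)(C)OC4)[C@H]4Oc6c(OC)cc(cc6OC)[C@@H]7Oc8c(OC)cc(/C=C/C=O)cc8[C@H]7CO | intermediate (not isolated)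
45 | CNP0192639.1 | COc1cc([C@@H](O)[C@H](CO)Oc2c(OC)cc([C@@H](O)[C@H](CO)Oc3c(OC)cc([C@@H]4Oc5c(OC)cc(/C=C/C=O)cc5[C@H]4CO)cc3OC)cc2OC)ccc1O | target

Total step count: 29
Longest linear sequence: 18 steps (steps 4–13, then 22–29, from methyl vanillate)

Steps most likely to fail

Step 13. The product phenol may be oxidised further (dehydrogenation to the benzofuran), the quinone methide may tautomerise to the stilbene with loss of C3, or oxidation may start on the wrong ring. The fallback closes the same O1–C2 bond without an oxidant, from a C2 carbinol, setting out from acid 10 and rejoining at 20. Acylation of auxiliary 21 through anhydride 12 (t-BuCOCl, Et3N; LiCl) would give the (R)-configured arylacetyl imide F1. Its dibutylboron Z-enolate F2 (Bu2BOTf, i-Pr2NEt) would add to aldehyde 2 in an Evans syn aldol to give the β-hydroxy imide F3; the boron aldol has the opposite facial sense to the alkylation, so the (R)-auxiliary sets the same C3 configuration as step 9. NaBH4 in wet THF would give the 1,3-diol F4, silylation of the primary hydroxyl (TBSCl, imidazole, 0 °C) the TBS ether F5, and hydrogenolysis (H2, Pd/C, EtOAc) the bis-phenol carbinol F6. Acid catalysis (PPTS, CH2Cl2, rt) would ionise the para-hydroxybenzylic alcohol, and the ring D phenol would close the ring under thermodynamic control to trans-20.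

Step 18 (step 24 repeats the operation on the less ionisable ring B carbinol). The activated benzylic carbinol next to the donor ring A may ionise, giving substitution with partial retention, or eliminate toward the enol ether. The fallback corrects Cα by oxidation and reduction instead of substitution, setting out from 30 and rejoining at 32. NaBH4 in wet THF would remove the auxiliary and give the threo diol F7 with the ring B ester intact. Pivaloylation of the primary hydroxyl (t-BuCOCl, pyridine, 0 °C) would give the monopivalate F8, and Dess–Martin periodinane (NaHCO3, CH2Cl2) the aryl ketone F9. Zn(BH4)2 in Et2O at −20 °C, delivering hydride through the chelate between the ketone and the β-aryloxy oxygen, should favour the erythro alcohol F10, as in reductions of α-aryloxy propiophenones. LiBH4 as in step 19 would then cleave the pivalate and reduce the ring B ester to give 32.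

Step 22. Under base the para-hydroxybenzyl aryl ether of 20 may reopen through the quinone methide, and the phenoxide may take the acyl group from the imide instead of displacing bromide. The fallback forms the same ether under neutral conditions, setting out from 20 and rejoining at 35. The lithium salt 23 would be acylated with benzyloxyacetyl chloride (THF, −78 °C) to give the benzyloxyacetyl imide F11. Hydrogenolysis (H2, Pd/C, EtOAc) would give the hydroxyacetyl imide F12, and a Mitsunobu etherification of 20 with this primary alcohol (PPh3, DIAD, THF, 0 °C → rt) would give 35.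

Further compounds
F1 | step 13 | (4R)-4-benzyl-3-{[2-(benzyloxy)-3-methoxy-5-(methoxycarbonyl)phenyl]acetyl}oxazolidin-2-one | COC(=O)c1cc(OC)c(OCc2ccccc2)c(CC(=O)N3[C@H](Cc4ccccc4)COC3=O)c1
F2 | step 13 | dibutylboron Z-enolate of F1 | COC(=O)c1cc(OC)c(OCc2ccccc2)c(/C=C(\OB(CCCC)CCCC)N3[C@H](Cc4ccccc4)COC3=O)c1
F3 | step 13 | (4R)-4-benzyl-3-{(2R,3R)-3-[4-(benzyloxy)-3,5-dimethoxyphenyl]-2-[2-(benzyloxy)-3-methoxy-5-(methoxycarbonyl)phenyl]-3-hydroxypropanoyl}oxazolidin-2-one (syn) | COC(=O)c1cc(OC)c(OCc2ccccc2)c(c1)[C@@H](C(=O)N3[C@H](Cc4ccccc4)COC3=O)[C@@H](O)c5cc(OC)c(OCc6ccccc6)c(OC)c5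
F4 | step 13 | methyl 4-(benzyloxy)-3-{(1R,2S)-1-[4-(benzyloxy)-3,5-dimethoxyphenyl]-1,3-dihydroxypropan-2-yl}-5-methoxybenzoate | COC(=O)c1cc(OC)c(OCc2ccccc2)c(c1)[C@@H](CO)[C@@H](O)c3cc(OC)c(OCc4ccccc4)c(OC)c3
F5 | step 13 | primary TBS ether of F4 | COC(=O)c1cc(OC)c(OCc2ccccc2)c(c1)[C@@H](CO[Si](C)(C)C(C)(C)C)[C@@H](O)c3cc(OC)c(OCc4ccccc4)c(OC)c3
F6 | step 13 | methyl 3-{1-[(tert-butyldimethylsilyl)oxy]-3-hydroxy-3-(4-hydroxy-3,5-dimethoxyphenyl)propan-2-yl}-4-hydroxy-5-methoxybenzoate, configuration as in F5 | COC(=O)c1cc(OC)c(O)c(c1)[C@@H](CO[Si](C)(C)C(C)(C)C)[C@@H](O)c2cc(OC)c(O)c(OC)c2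
F7 | step 18 | methyl 4-{[(1S,2S)-1,3-dihydroxy-1-{3-methoxy-4-[(triisopropylsilyl)oxy]phenyl}propan-2-yl]oxy}-3,5-dimethoxybenzoate (threo) | COc1cc(ccc1O[Si](C(C)C)(C(C)C)C(C)C)[C@H](O)[C@H](CO)Oc2c(OC)cc(cc2OC)C(=O)OC
F8 | step 18 | primary pivalate of F7 | COc1cc(ccc1O[Si](C(C)C)(C(C)C)C(C)C)[C@H](O)[C@H](COC(=O)C(C)(C)C)Oc2c(OC)cc(cc2OC)C(=O)OC
F9 | step 18 | aryl ketone from F8, (S) at the aryloxy-bearing carbon | COc1cc(ccc1O[Si](C(C)C)(C(C)C)C(C)C)C(=O)[C@H](COC(=O)C(C)(C)C)Oc2c(OC)cc(cc2OC)C(=O)OC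
F10 | step 18 | erythro (αR,βS) alcohol, primary pivalate | COc1cc(ccc1O[Si](C(C)C)(C(C)C)C(C)C)[C@@H](O)[C@H](COC(=O)C(C)(C)C)Oc2c(OC)cc(cc2OC)C(=O)OC
F11 | step 22 | (4R)-4-benzyl-3-[(benzyloxy)acetyl]oxazolidin-2-one | O=C(COCc1ccccc1)N2[C@H](Cc3ccccc3)COC2=O
F12 | step 22 | (4R)-4-benzyl-3-(hydroxyacetyl)oxazolidin-2-one | OCC(=O)N1[C@H](Cc2ccccc2)COC1=O
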